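- Per second, the substrate in both flasks is lost at 0.0116 /s, the sum of the constants for its first step to the intermediate and its forward step to the dormant form.

| flask | substrate | first nucleophile | second nucleophile | time |
|---|---|---|---|---|
| Thursday's | 0.10 M | 1.30 equiv | 3.00 equiv | 2.5 min |
| Wednesday's | 0.10 M | 1.30 equiv | 3.00 equiv | 4.0 min |

    substrate → intermediate (k1 = 0.0091 /s)
    first nucleophile + intermediate ⇌ target (K2 = 22 /M, k2 = 16 /M/s)
    second nucleophile + intermediate → other capture product (k3 = 3.6 /M/s)
    substrate ⇌ dormant form (K4 = 1.1, k4 = 0.0025 /s)

- which of these there is most of at the end, counted by the substrate in it, Thursday's (substrate / other capture product / intermediate / target)
- which of these there is most of at the end, counted by the substrate in it, Wednesday's (substrate / other capture product / intermediate / target)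
- how much there is at the end of the one of these that leads, in percent of the substrate charged: Thursday's
- how much there is at the end of the one of these that leads, in percent of the substrate charged: Wednesday's

- At Thursday's charges, the intermediate has a half-life of 0.64 s against the second nucleophile, far shorter than the substrate's 1.3 min by the first step. The first step is therefore the rate-limiting step on the way to other capture product.
- The target gives the intermediate back at 0.727 /s, much faster than the substrate is lost. The target is thus a brief holding place, and substrate through the first step is counted as other capture product.
- The capture share, the first step's constant over the loss constant, is 78.4%.
- Integrating the first-order loss, c(substrate) falls as exp(−loss constant × time). Other capture product is then the capture share times the substrate lost. The way back from the dormant form, at 0.00227 /s, is left out.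
- On my reckoning, at 2.5 min Thursday's flask will be led by other capture product, at 64.7%.
- At 4.0 min Wednesday's flask will be led by other capture product, at 73.6%.
- Leave the nucleophile charges untouched and watch the clock: neither charge stands in the expression for other capture product, but the time does.
- The forecast names other capture product at 65.7% for Thursday's and other capture product at 76.3% for Wednesday's, a little above my figures. Its ground: “The target forms quickly but reverts within seconds”.
- The simulation gives other capture product at 65.0% for Thursday's and other capture product at 76.3% for Wednesday's, so the forecast stands, and one exponential with the capture share comes within 2.7 percentage points on Wednesday's. Read the same flask as Wednesday's at 1.0 min, and the reckoning leaves 49.9% as substrate and puts 39.3% into other capture product. That neighbour is led by substrate, at 50.5%, with other capture product at 37.5%.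

All constants stand for no real mixture; what happens was integrated by code.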